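## Retrosynthetic overview

- Target ⇐ its tris(benzyl ether) by hydrogenolysis. The oxane is the only ring made, and it is closed last, in the key step.
- Oxane ⇐ open-chain (3S)-3-aryl-3-(alk-1-en-2-yloxy)propanal by C4–C5 bond formation: the enol ether carbon C5 adds to the aldehyde carbon C4, and a silane reduces the ring oxocarbenium ion at C6, so C4 and C6 are set in one operation.
- Enabling feature: in the oxane ring, C4(OH)–C5H2–C6(H)–O1 is an aldol retron whose acceptor oxygen is the ring oxygen. C6 can therefore be carried as an O1-bound enol ether/oxocarbenium carbon and C5 as its nucleophilic methylene.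
- Enol ether ⇐ ester (carbonyl methylenation supplies C5) ⇐ (S)-1-aryl-3-silyloxypropan-1-ol + 3-arylpropanoic acid.
- C2 is the one centre set by catalysis (asymmetric allylation of the protected aryl aldehyde); it relays to C4 and C6.

Key step: step 9

Remark: atom numbers in the text follow the oxane ring of the target (O1, C2 bearing the aryl group, C4 the carbinol carbon, C6 bearing the arylethyl chain) and are carried back to the open-chain precursors.

## Route

Step 1
Reactants: 1 3,4-dihydroxy-5-methoxybenzaldehyde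
Product: 2 3,4-bis(benzyloxy)-5-methoxybenzaldehyde
Conditions: BnBr (2.3 equiv), K2CO3, DMF, 60 °C
Reagents that add atoms: benzyl bromide, BrCc1ccccc1
Why: Williamson ether synthesis: carbonate deprotonates both phenols, which displace bromide from benzyl bromide, while the aldehyde is inert to these conditions.

Step 2
Reactants: 2 3,4-bis(benzyloxy)-5-methoxybenzaldehyde
Product: 3 (1S)-1-[3,4-bis(benzyloxy)-5-methoxyphenyl]but-3-en-1-ol
Conditions: allylSnBu3 (1.5 equiv), (S)-BINOL (20 mol%), Ti(OiPr)4 (10 mol%), 4 Å MS, CH2Cl2, −20 °C; sat. NaHCO3 work-up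
Reagents that add atoms: allyltributylstannane, C=CC[Sn](CCCC)(CCCC)CCCC
Why: Keck asymmetric allylation: the (S)-BINOL–Ti(OiPr)4 Lewis acid activates the aldehyde and exposes its si face to the allylstannane, which sets the (S) carbinol centre (the later C2) as the only catalysis-derived stereocentre of the route.

Step 3
Reactants: 3 (1S)-1-[3,4-bis(benzyloxy)-5-methoxyphenyl]but-3-en-1-ol
Product: 5 (1S)-1-[3,4-bis(benzyloxy)-5-methoxyphenyl]propane-1,3-diol, via hydroxy aldehyde 4 (not isolated)
Conditions: OsO4 (2 mol%), NaIO4 (4 equiv), 2,6-lutidine, dioxane/H2O 3:1, rt; extractive work-up, then NaBH4, MeOH, 0 °C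
Reagents that add atoms: osmium tetroxide, O=[Os](=O)(=O)=O (catalytic oxygen carrier); sodium periodate, [Na+].[O-]I(=O)(=O)=O (terminal oxidant)
Why: Lemieux–Johnson oxidation (OsO4-catalysed dihydroxylation with periodate glycol cleavage) removes the terminal alkene carbon and NaBH4 reduces aldehyde 4 before it can dehydrate, so the C4 oxygen is installed without any bond to the stereocentre being touched.

Step 4
Reactants: 5 (1S)-1-[3,4-bis(benzyloxy)-5-methoxyphenyl]propane-1,3-diol
Product: 6 (1S)-1-[3,4-bis(benzyloxy)-5-methoxyphenyl]-3-[(tert-butyldimethylsilyl)oxy]propan-1-ol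
Conditions: TBSCl (1.05 equiv), imidazole, CH2Cl2, 0 °C
Reagents that add atoms: tert-butyldimethylsilyl chloride, CC(C)(C)[Si](C)(C)Cl
Why: Chemoselective silylation: the unhindered primary hydroxyl reacts with the bulky silyl chloride far faster than the secondary benzylic one, which stays free for acylation.

Step 5
Reactants: 6 (1S)-1-[3,4-bis(benzyloxy)-5-methoxyphenyl]-3-[(tert-butyldimethylsilyl)oxy]propan-1-ol; 7 3-[4-(benzyloxy)phenyl]propanoic acid
Product: 8 (1S)-1-[3,4-bis(benzyloxy)-5-methoxyphenyl]-3-[(tert-butyldimethylsilyl)oxy]propyl 3-[4-(benzyloxy)phenyl]propanoate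
Conditions: DCC, DMAP (cat.), CH2Cl2, 0 °C → rt
Reagents that add atoms: none
Why: Steglich esterification: the DCC-activated acid is transferred by DMAP to the secondary alcohol oxygen, so the C–O bond at the stereocentre is not broken and configuration is retained.

Step 6
Reactants: 8 (1S)-1-[3,4-bis(benzyloxy)-5-methoxyphenyl]-3-[(tert-butyldimethylsilyl)oxy]propyl 3-[4-(benzyloxy)phenyl]propanoate
Product: 9 tert-butyl{(3S)-3-[3,4-bis(benzyloxy)-5-methoxyphenyl]-3-({4-[4-(benzyloxy)phenyl]but-1-en-2-yl}oxy)propoxy}dimethylsilane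
Conditions: Cp2TiMe2 (3 equiv), toluene/THF, 65 °C, dark; filtration through Et3N-treated basic alumina
Reagents that add atoms: dimethyltitanocene Cp2TiMe2, [CH3-].[CH3-].[Ti+4].c1cc[cH-]c1.c1cc[cH-]c1
Why: Petasis methylenation: thermolysis of Cp2TiMe2 gives Cp2Ti=CH2, which converts the ester carbonyl through an oxatitanacyclobutane into the 2-alkoxyalkene (its CH2 is the later C5) under non-acidic conditions that spare silyl and benzyl ethers.

Step 7
Reactants: 9 tert-butyl{(3S)-3-[3,4-bis(benzyloxy)-5-methoxyphenyl]-3-({4-[4-(benzyloxy)phenyl]but-1-en-2-yl}oxy)propoxy}dimethylsilane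
Product: 10 (3S)-3-[3,4-bis(benzyloxy)-5-methoxyphenyl]-3-({4-[4-(benzyloxy)phenyl]but-1-en-2-yl}oxy)propan-1-ol
Conditions: Bu4NF (1.2 equiv), THF, 0 °C; NaHCO3 work-up; Et3N-deactivated silica
Reagents that add atoms: none
Why: Fluoride desilylation driven by the strong Si–F bond; the basic medium leaves the acid-labile 2-alkoxyalkene intact.

Step 8
Reactants: 10 (3S)-3-[3,4-bis(benzyloxy)-5-methoxyphenyl]-3-({4-[4-(benzyloxy)phenyl]but-1-en-2-yl}oxy)propan-1-ol
Product: 11 (3S)-3-[3,4-bis(benzyloxy)-5-methoxyphenyl]-3-({4-[4-(benzyloxy)phenyl]but-1-en-2-yl}oxy)propanal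
Conditions: (nPr4N)(RuO4) (5 mol%), N-methylmorpholine N-oxide (1.5 equiv), 4 Å MS, CH2Cl2, 0 °C → rt; short basic alumina plug, used at once
Reagents that add atoms: none
Why: Ley–Griffith oxidation: the perruthenate/N-oxide system oxidises the primary alcohol to the aldehyde under neutral, non-aqueous conditions that avoid both enol ether hydrolysis and over-oxidation.

Step 9
Reactants: 11 (3S)-3-[3,4-bis(benzyloxy)-5-methoxyphenyl]-3-({4-[4-(benzyloxy)phenyl]but-1-en-2-yl}oxy)propanal
Product: 14 (2S,4R,6S)-2-[3,4-bis(benzyloxy)-5-methoxyphenyl]-6-{2-[4-(benzyloxy)phenyl]ethyl}oxan-4-ol, via oxocarbenium triflate 12 (not isolated), via triethylsilyl ether 13 (not isolated)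
Conditions: Et3SiH (3 equiv), Et3SiOTf (0.1 equiv), 2,6-di-tert-butyl-4-methylpyridine (0.2 equiv), CH2Cl2 (0.02 M), −78 °C; then Bu4NF, THF, −78 °C → rt
Reagents that add atoms: none
Why: Proposed new method: Et3SiOTf silylates the aldehyde oxygen, the enol ether carbon C5 adds to the activated carbonyl carbon C4 (intramolecular Mukaiyama-type aldol, also describable as an enol ether Prins closure), and the ring oxocarbenium ion 12 so formed accepts hydride from Et3SiH at C6, which returns the silyl triflate and leaves 13, whose Si–O bond fluoride then cleaves in the same flask. The closest known reaction types are the Mukaiyama aldol–Prins cascade (a 2-alkoxyalkene adds to a Lewis-acid-activated aldehyde and the oxocarbenium ion is trapped), the Petasis–Ferrier rearrangement (enol/oxocarbenium recombination to cis-2,6-disubstituted oxan-4-ones) and silane reductive etherification through ring oxocarbenium ions; their intramolecular merger on a 3-(alk-1-en-2-yloxy)aldehyde has not been shown. The oxane is closed in a 6-(enolendo)-exo-trig mode through a chair-like transition state. C4 is controlled by the C2 centre: with the aryl group equatorial, the silylated carbonyl oxygen takes the equatorial position, antiperiplanar to the enol ether double bond and away from the C6 side chain, so the C4 oxygen ends cis to the aryl group; C6 is controlled by axial hydride delivery to the half-chair oxocarbenium ion with the aryl group pseudo-equatorial, which places the side chain equatorial (2,6-cis). The step needs C–C bond formation to outrun direct hydride transfer to the aldehyde, which the tethered 2-alkoxyalkene secures by being a far stronger nucleophile than the silane and reacting through a six-membered transition state; it also needs the benzylic C2–O1 bond to survive, for which the substrate offers a 3,4,5-trioxygenated ring whose para oxygen is twisted out of conjugation by its two ortho neighbours, helped by −78 °C and a non-chelating silicon Lewis acid.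

Step 10
Reactants: 14 (2S,4R,6S)-2-[3,4-bis(benzyloxy)-5-methoxyphenyl]-6-{2-[4-(benzyloxy)phenyl]ethyl}oxan-4-ol
Product: 15 (2S,4R,6S)-2-(3,4-dihydroxy-5-methoxyphenyl)-6-[2-(4-hydroxyphenyl)ethyl]oxan-4-ol
Conditions: H2 (1 atm), Pd/C (10 wt%), EtOAc/MeOH 1:1, rt; work-up under N2
Reagents that add atoms: none
Why: Catalytic hydrogenolysis: the three aryl benzyl ethers are cleaved under neutral conditions much faster than the hindered ring C2–O1 bond, and no stereocentre is involved.

## Compound list

1 | 3,4-dihydroxy-5-methoxybenzaldehyde (5-hydroxyvanillin) | COc1cc(C=O)cc(O)c1O | starting material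
2 | 3,4-bis(benzyloxy)-5-methoxybenzaldehyde | COc1cc(C=O)cc(OCc2ccccc2)c1OCc1ccccc1 | intermediate
3 | (1S)-1-[3,4-bis(benzyloxy)-5-methoxyphenyl]but-3-en-1-ol | COc1cc([C@@H](O)CC=C)cc(OCc2ccccc2)c1OCc1ccccc1 | intermediate
4 | (3S)-3-[3,4-bis(benzyloxy)-5-methoxyphenyl]-3-hydroxypropanal | COc1cc([C@@H](O)CC=O)cc(OCc2ccccc2)c1OCc1ccccc1 | intermediate (not isolated)
5 | (1S)-1-[3,4-bis(benzyloxy)-5-methoxyphenyl]propane-1,3-diol | COc1cc([C@@H](O)CCO)cc(OCc2ccccc2)c1OCc1ccccc1 | intermediate
6 | (1S)-1-[3,4-bis(benzyloxy)-5-methoxyphenyl]-3-[(tert-butyldimethylsilyl)oxy]propan-1-ol | COc1cc([C@@H](O)CCO[Si](C)(C)C(C)(C)C)cc(OCc2ccccc2)c1OCc1ccccc1 | intermediate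
7 | 3-[4-(benzyloxy)phenyl]propanoic acid | OC(=O)CCc1ccc(OCc2ccccc2)cc1 | starting material
8 | (1S)-1-[3,4-bis(benzyloxy)-5-methoxyphenyl]-3-[(tert-butyldimethylsilyl)oxy]propyl 3-[4-(benzyloxy)phenyl]propanoate | COc1cc([C@@H](OC(=O)CCc2ccc(OCc3ccccc3)cc2)CCO[Si](C)(C)C(C)(C)C)cc(OCc2ccccc2)c1OCc1ccccc1 | intermediate
9 | tert-butyl{(3S)-3-[3,4-bis(benzyloxy)-5-methoxyphenyl]-3-({4-[4-(benzyloxy)phenyl]but-1-en-2-yl}oxy)propoxy}dimethylsilane | COc1cc([C@@H](OC(=C)CCc2ccc(OCc3ccccc3)cc2)CCO[Si](C)(C)C(C)(C)C)cc(OCc2ccccc2)c1OCc1ccccc1 | intermediate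
10 | (3S)-3-[3,4-bis(benzyloxy)-5-methoxyphenyl]-3-({4-[4-(benzyloxy)phenyl]but-1-en-2-yl}oxy)propan-1-ol | COc1cc([C@@H](OC(=C)CCc2ccc(OCc3ccccc3)cc2)CCO)cc(OCc2ccccc2)c1OCc1ccccc1 | intermediate
11 | (3S)-3-[3,4-bis(benzyloxy)-5-methoxyphenyl]-3-({4-[4-(benzyloxy)phenyl]but-1-en-2-yl}oxy)propanal | COc1cc([C@@H](OC(=C)CCc2ccc(OCc3ccccc3)cc2)CC=O)cc(OCc2ccccc2)c1OCc1ccccc1 | intermediate
12 | (2S,4S)-2-[3,4-bis(benzyloxy)-5-methoxyphenyl]-6-{2-[4-(benzyloxy)phenyl]ethyl}-4-[(triethylsilyl)oxy]-2,3,4,5-tetrahydropyrylium trifluoromethanesulfonate (aryl and silyloxy groups cis) | COc1cc([C@@H]2C[C@H](O[Si](CC)(CC)CC)CC(CCc3ccc(OCc4ccccc4)cc3)=[O+]2)cc(OCc2ccccc2)c1OCc1ccccc1.[O-]S(=O)(=O)C(F)(F)F | intermediate (not isolated)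
13 | {[(2S,4R,6S)-2-[3,4-bis(benzyloxy)-5-methoxyphenyl]-6-{2-[4-(benzyloxy)phenyl]ethyl}oxan-4-yl]oxy}triethylsilane | COc1cc([C@@H]2C[C@H](O[Si](CC)(CC)CC)C[C@H](CCc3ccc(OCc4ccccc4)cc3)O2)cc(OCc2ccccc2)c1OCc1ccccc1 | intermediate (not isolated)
14 | (2S,4R,6S)-2-[3,4-bis(benzyloxy)-5-methoxyphenyl]-6-{2-[4-(benzyloxy)phenyl]ethyl}oxan-4-ol | COc1cc([C@@H]2C[C@H](O)C[C@H](CCc3ccc(OCc4ccccc4)cc3)O2)cc(OCc2ccccc2)c1OCc1ccccc1 | intermediate
15 | (2S,4R,6S)-2-(3,4-dihydroxy-5-methoxyphenyl)-6-[2-(4-hydroxyphenyl)ethyl]oxan-4-ol | COc1cc([C@@H]2C[C@H](O)C[C@H](CCc3ccc(O)cc3)O2)cc(O)c1O | target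

## Step count and risks

Total step count: 10. Longest linear sequence: 10 steps (1 → 15); acid 7 enters in step 5.

Steps most likely to fail:

1. Step 9 (carries the label). Three processes could defeat it:
   - hydride transfer from the silane to the silyl-activated aldehyde before the C–C bond forms;
   - attack on the aldehyde face that puts the C4 oxygen axial;
   - heterolysis of the benzylic C2–O1 bond of the oxocarbenium ion, with loss of configuration at C2.

   The fallback is known chemistry. It sets out from 3 and 7 and comes back at 14. Steglich esterification (DCC, DMAP) of 3 with 7 should give (1S)-1-[3,4-bis(benzyloxy)-5-methoxyphenyl]but-3-en-1-yl 3-[4-(benzyloxy)phenyl]propanoate F1. Reductive acetylation of the ester (iBu2AlH, CH2Cl2, −78 °C; then pyridine, DMAP, Ac2O) should give the α-acetoxy ether 1-({(1S)-1-[3,4-bis(benzyloxy)-5-methoxyphenyl]but-3-en-1-yl}oxy)-3-[4-(benzyloxy)phenyl]propyl acetate F2. A segment-coupling Prins cyclisation (BF3·OEt2, AcOH, hexanes/CH2Cl2, 0 °C or below) should then close the oxane through a chair transition state, with equatorial capture of the 4-oxanyl cation by acetate, to give (2S,4R,6S)-2-[3,4-bis(benzyloxy)-5-methoxyphenyl]-6-{2-[4-(benzyloxy)phenyl]ethyl}oxan-4-yl acetate F3. Methanolysis (K2CO3, MeOH) should return 14. The temperature is kept low to limit 2-oxonia-Cope scrambling at the aryl-bearing centre.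

2. Step 6. Methylenation of the hindered secondary ester may stay incomplete while the titanium methylidene decays thermally, and the 2-alkoxyalkene may be hydrolysed on contact with acidic surfaces during isolation.

   The fallback builds the enol ether by ketal exchange and elimination instead of carbonyl olefination. It sets out from 6 and comes back at 9. Benzylation (BnBr, K2CO3, acetone) of commercial 4-(4-hydroxyphenyl)butan-2-one should give 4-[4-(benzyloxy)phenyl]butan-2-one F4. Ketalisation (HC(OMe)3, MeOH, TsOH cat.) should give 4-[4-(benzyloxy)phenyl]-2,2-dimethoxybutane F5. Exchange of one methoxy group for alcohol 6 (pyridinium p-toluenesulfonate cat., toluene, removal of MeOH) should give the mixed ketal tert-butyl{(3S)-3-[3,4-bis(benzyloxy)-5-methoxyphenyl]-3-({4-[4-(benzyloxy)phenyl]-2-methoxybutan-2-yl}oxy)propoxy}dimethylsilane F6. Me3SiOTf/iPr2NEt (CH2Cl2, −20 °C) should then remove the small methoxy group and a methyl proton to give 9.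

3. Step 2. Turnover may be slow with the electron-rich aldehyde, and an uncatalysed background allylation may erode the enantioselectivity.

   The fallback replaces asymmetric C–C bond formation by racemic addition and enzymatic resolution. It sets out from 2 and comes back at 3. AllylMgBr (THF, 0 °C) should give racemic 1-[3,4-bis(benzyloxy)-5-methoxyphenyl]but-3-en-1-ol F7. Immobilised Candida antarctica lipase B with vinyl acetate (tert-butyl methyl ether, 35 °C) should acylate the (R)-enantiomer, the usual lipase preference for 1-arylalkan-1-ols, to (1R)-1-[3,4-bis(benzyloxy)-5-methoxyphenyl]but-3-en-1-yl acetate F8. This leaves (S)-alcohol 3, at most half of the material, to be separated by chromatography.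

## Further compounds

F1 | step 9 | (1S)-1-[3,4-bis(benzyloxy)-5-methoxyphenyl]but-3-en-1-yl 3-[4-(benzyloxy)phenyl]propanoate | COc1cc([C@@H](OC(=O)CCc2ccc(OCc3ccccc3)cc2)CC=C)cc(OCc2ccccc2)c1OCc1ccccc1
F2 | step 9 | 1-({(1S)-1-[3,4-bis(benzyloxy)-5-methoxyphenyl]but-3-en-1-yl}oxy)-3-[4-(benzyloxy)phenyl]propyl acetate (both epimers at the acetal carbon) | COc1cc([C@@H](OC(OC(C)=O)CCc2ccc(OCc3ccccc3)cc2)CC=C)cc(OCc2ccccc2)c1OCc1ccccc1
F3 | step 9 | (2S,4R,6S)-2-[3,4-bis(benzyloxy)-5-methoxyphenyl]-6-{2-[4-(benzyloxy)phenyl]ethyl}oxan-4-yl acetate | COc1cc([C@@H]2C[C@H](OC(C)=O)C[C@H](CCc3ccc(OCc4ccccc4)cc3)O2)cc(OCc2ccccc2)c1OCc1ccccc1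
F4 | step 6 | 4-[4-(benzyloxy)phenyl]butan-2-one | CC(=O)CCc1ccc(OCc2ccccc2)cc1
F5 | step 6 | 4-[4-(benzyloxy)phenyl]-2,2-dimethoxybutane | CC(OC)(OC)CCc1ccc(OCc2ccccc2)cc1
F6 | step 6 | tert-butyl{(3S)-3-[3,4-bis(benzyloxy)-5-methoxyphenyl]-3-({4-[4-(benzyloxy)phenyl]-2-methoxybutan-2-yl}oxy)propoxy}dimethylsilane (both ketal epimers) | COc1cc([C@@H](OC(C)(OC)CCc2ccc(OCc3ccccc3)cc2)CCO[Si](C)(C)C(C)(C)C)cc(OCc2ccccc2)c1OCc1ccccc1
F7 | step 2 | racemic 1-[3,4-bis(benzyloxy)-5-methoxyphenyl]but-3-en-1-ol | COc1cc(C(O)CC=C)cc(OCc2ccccc2)c1OCc1ccccc1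
F8 | step 2 | (1R)-1-[3,4-bis(benzyloxy)-5-methoxyphenyl]but-3-en-1-yl acetate | COc1cc([C@H](OC(C)=O)CC=C)cc(OCc2ccccc2)c1OCc1ccccc1
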